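**Slow flasks.** Slowness is not what we rank: the flasks below are ordered by product, as a share of the starting material charged, at two times, from the earlier runs.

| flask | starting material | partner | initiator | remark | time |
|---|---|---|---|---|---|
| teal | 7.2 mM | 24 mM | 0.36 mM | run made earlier |  |
| violet | 30 mM | 24 mM | 0.36 mM | run made earlier |  |
| ochre | 24 mM | 26 mM | 0.36 mM | run made earlier |  |
| south | 24 mM | 24.0 mM | 0.20 mM |  | 15 min |
| south-west | 12 mM | 15.0 mM | 0.50 mM |  | 15 min |
| west | 40 mM | 24.0 mM | 0.36 mM |  | 15 min |
| east | 24 mM | 24.0 mM | 0.36 mM |  | 15 min |
| south-east | 24 mM | 50.0 mM | 0.20 mM |  | 15 min |

- teal (time / min: product / %, starting material / %): 0.833: 42.4, 57.8; 1.33: 64.7, 34.9; 2.00: 88.0, 9.7; 3.00: 99.1, 0; 5.00: 98.0, 0.2; 6.00: 97.9, 0.1; 10.0: 98.1, 0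
- violet (time / min: product / %, starting material / %): 0.833: 11.1, 88.8; 1.33: 16.0, 84.4; 2.00: 23.2, 76.5; 3.00: 30.8, 68.4; 5.00: 43.8, 55.6; 6.00: 48.3, 50.6; 10.0: 60.6, 37.7
- ochre (time / min: product / %, starting material / %): 1.00: 15.9, 83.5; 2.50: 36.8, 62.1; 5.00: 59.2, 40.3; 8.00: 74.9, 22.8; 10.0: 82.2, 16.8

(scatter of a reading: 0.5 percentage points)

- ranking by amount of product, in percent of the starting material charged, from high to low, at 15 min (south / south-west / west / east / south-east)
- the same order at 1.0 h (south / south-west / west / east / south-east)
- the amount of product, in percent of the starting material charged of the flask you put first, at 15 min
- the amount of product, in percent of the starting material charged of the flask you put last, at 15 min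

- in percentages every species weighs as the starting material in it: one ended chains counts as two
- the analysis behind the earlier runs scatters by 0.5 percentage points, standard deviation
- steps thought possible: 2 first chain carrier -> ended chains; partner + first chain carrier -> product + second chain carrier; initiator -> 2 initiating radical; starting material + initiating radical -> capped initiator + first chain carrier; starting material + second chain carrier -> released group + first chain carrier
- no earlier run changes the charge of initiator; that part of a forecast is a guess

**The odd pair.** At 0.833 min the teal run shows 42.4% product and the violet run 11.1%, though violet differs in holding 4.17 times teal's starting material. Counted as a share of the partner charge, one partner per product, the same readings give 12.7% and 13.9%. So the two flasks have spent close shares of their partner, and violet divides by a larger charge.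

**The exponent.** In violet, the logarithm of partner charged over partner left reads 0.793 at 5.00 min and 1.42 at 10.0 min; ochre reads 1.42 at 10.0 min. We let each equal stretch add the same fraction of the stretch before, which gives 1.91 at 15 min: the partner exponent, the natural logarithm of partner charged over partner left. The stretches sum to 3.72, and by 1.0 h they reach 3.51.

**Our ranking.** West then stands at 51.1% of its starting material, and east at 85.2%. No run varies initiator, so we guess that the exponent follows the root of its charge, which puts south at 75.9%. South-west's partner could cover 1.12 of its charge and south-east's 1.58, so starting material is the limiting reagent in both. Taking one starting material lost per initiating radical made until then, we reckon south-west 95.0% and south-east 99.3%. At 1.0 h east reaches 97.0%, more than south-west.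

**The forecast.** The forecast gives south-east > south-west > east > south > west, then south-east > east > south-west > south > west, with top 99.3% (98.5% to 99.8%) and low 51% (48.5% to 53%), holding that the “rate is first order in partner and nearly independent of starting material”.

**The result.** The flasks give south-east > south-west > east > south > west, then south-east > east > south-west > south > west, with top 99.4% and low 51.3%.

    2 first chain carrier → ended chains (k = 8.00 × 10⁶ L mol⁻¹ s⁻¹)
    partner + first chain carrier → product + second chain carrier (k = 11300 L mol⁻¹ s⁻¹)
    initiator → 2 initiating radical (k = 0.0914 min⁻¹)
    starting material + initiating radical → capped initiator + first chain carrier (k = 79700 L mol⁻¹ s⁻¹)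
    starting material + second chain carrier → released group + first chain carrier (k = 1.44 × 10⁵ L mol⁻¹ min⁻¹)

**Less partner.** West's exponent of 1.91 reckons 14.8% of its partner left, and the flask holds 14.6%. South-east's top moves by 5 points at 29.8 mM of partner, and the neighbouring flask goes lower, at 0.500 equiv. Its exponent, scaled for initiator, is 1.42, which leaves 24.2% of the partner and gives 37.9% product. The flask holds 23.8% of its partner and 38.1% product, with 60.7% of the starting material left.

All runs are simulated from invented constants; scatter was added.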